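**Retrosynthetic overview**

1. The target is epicatechin-(4β→8)-M-(4β→8)-catechin (units U, M, L from the top), where M is a 5-deoxy 2,3-cis-3,4-trans-flavan-3-ol. The strategy rests on ring A of M: its C8, the carbon between O1 and O7, carries unit U, so C4a is the only free carbon ortho to O1, and C4 of M is the benzylic carbon bonded to C8 of the phloroglucinol ring A of L.
2. The last skeletal bond is C4–C4a of M, made by 6-endo opening of a trans C3–C4 epoxide by the tethered aryl ether ring, so ring C of M is the last ring formed; hydrogenolysis of thirteen benzyl ethers follows.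
3. The glycidyl ether comes from a Mitsunobu coupling (O1–C2 bond, inversion) of phenol 11 with the erythro epoxy alcohol 22.
4. Phenol 11 (ring A of M already carrying U) comes from the C4 cation of benzylated epicatechin and C2 of cyclohexane-1,3-dione, then O-benzylation and dehydrogenation to the arene.
5. Epoxy alcohol 22 comes from benzylated catechin-8-carbaldehyde and 3′,4′-bis(benzyloxy)acetophenone: E-enone, nucleophilic asymmetric epoxidation, chelation-controlled reduction.

Key step: step 16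

Assumption: flavan numbering (O1, C2–C4, C4a, C5–C8, C8a, primes for ring B) is used within each unit; "penta-O-benzylepicatechin-4β-yl" and "penta-O-benzylcatechin-8-yl" mean the 3,5,7,3′,4′-pentabenzyl ethers; the aryl epoxides 21–23 are treated as acid-labile (base-washed glassware, Et3N-deactivated silica), and because unit L is one enantiomer the two epoxide series are diastereomers, so the sense of step 13 can be checked directly.

**Route**

Step 1
Reactants: 1 (−)-epicatechin
Product: 2 5,7,3′,4′-tetra-O-benzyl-(−)-epicatechin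
Conditions: BnBr, K2CO3, DMF, rt
Reagents that add atoms: benzyl bromide, BrCc1ccccc1
Why: Williamson etherification in which K2CO3 deprotonates only the four phenols, so the secondary 3-OH and both stereocentres stay untouched.

Step 2
Reactants: 2 5,7,3′,4′-tetra-O-benzyl-(−)-epicatechin
Product: 3 3,5,7,3′,4′-penta-O-benzyl-(−)-epicatechin
Conditions: NaH, BnBr, DMF, 0 °C to rt
Reagents that add atoms: benzyl bromide, BrCc1ccccc1
Why: Williamson etherification of the secondary alkoxide; no free phenoxide is left, so base-induced epimerisation at C2 through a quinone methide is excluded.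

Step 3
Reactants: 3 3,5,7,3′,4′-penta-O-benzyl-(−)-epicatechin
Product: 4 4β-(2-ethoxyethoxy)-penta-O-benzylepicatechin (3,4-trans)
Conditions: DDQ, 2-ethoxyethanol, CH2Cl2, rt
Reagents that add atoms: 2-ethoxyethanol, CCOCCO
Why: DDQ benzylic oxidation (hydride abstraction at C4, activated by the oxygenated ring A) followed by capture of the cation by the alcohol anti to the 3-benzyloxy group, which sets the 4β (3,4-trans) centre.

Step 4
Reactants: 4 4β-(2-ethoxyethoxy)-penta-O-benzylepicatechin; 5 cyclohexane-1,3-dione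
Product: 6 2-(penta-O-benzylepicatechin-4β-yl)cyclohexane-1,3-dione (enol form)
Conditions: 5 (5 equiv), BF3·OEt2 (0.3 equiv), CH2Cl2–THF, −40 to 0 °C
Reagents that add atoms: none
Why: Lewis-acid SN1 alkylation of a 1,3-diketone by the flavan-4-yl cation: C2 of the dione is its only carbon nucleophile and becomes C8 of unit M, attack anti to the 3-benzyloxy group sets the 4β centre of unit U, and any O-alkylated enol ether re-ionises and funnels to the C-alkylated product.

Step 5
Reactants: 6 2-(penta-O-benzylepicatechin-4β-yl)cyclohexane-1,3-dione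
Product: 7 3-(benzyloxy)-2-(penta-O-benzylepicatechin-4β-yl)cyclohex-2-en-1-one
Conditions: BnBr, Cs2CO3, DMF, rt
Reagents that add atoms: benzyl bromide, BrCc1ccccc1
Why: O-alkylation of the vinylogous acid (Williamson type); the bulky secondary flavanyl group at C2 blocks quaternary C-alkylation and the two enol oxygens are equivalent, so one monobenzyl vinylogous ester should form and the later statistical monobenzylation of a symmetric resorcinol is avoided.

Step 6
Reactants: 7 3-(benzyloxy)-2-(penta-O-benzylepicatechin-4β-yl)cyclohex-2-en-1-one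
Product: 11 3-(benzyloxy)-2-(penta-O-benzylepicatechin-4β-yl)phenol, via α′-phenylselenide 8 (not isolated), via selenoxide 9 (not isolated), via cyclohexa-2,5-dienone 10 (not isolated)
Conditions: LiN(iPr)2, THF, −78 °C; PhSeCl; then H2O2, pyridine, CH2Cl2, 0 °C to rt
Reagents that add atoms: none
Why: Kinetic α′-enolate selenenylation and selenoxide syn-elimination of a vinylogous ester give the cross-conjugated dienone, which tautomerises to the resorcinol monobenzyl ether, so aromatisation and differentiation of the two oxygens happen together.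

Step 7
Reactants: 12 (+)-catechin
Product: 13 5,7,3′,4′-tetra-O-benzyl-(+)-catechin
Conditions: BnBr, K2CO3, DMF, rt
Reagents that add atoms: benzyl bromide, BrCc1ccccc1
Why: Williamson etherification selective for the four phenols, as in step 1.

Step 8
Reactants: 13 5,7,3′,4′-tetra-O-benzyl-(+)-catechin
Product: 14 3,5,7,3′,4′-penta-O-benzyl-(+)-catechin
Conditions: NaH, BnBr, DMF, 0 °C to rt
Reagents that add atoms: benzyl bromide, BrCc1ccccc1
Why: Williamson etherification of the 3-alkoxide, as in step 2.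

Step 9
Reactants: 14 3,5,7,3′,4′-penta-O-benzyl-(+)-catechin
Product: 15 8-bromo-penta-O-benzylcatechin
Conditions: NBS (1.0 equiv), CH2Cl2, −78 to 0 °C
Reagents that add atoms: N-bromosuccinimide, O=C1CCC(=O)N1Br
Why: Electrophilic aromatic bromination, which in 5,7-di-O-benzylflavans goes to C8 because C6 lies between two benzyloxy groups and is the more hindered of the two activated positions.

Step 10
Reactants: 15 8-bromo-penta-O-benzylcatechin
Product: 17 penta-O-benzylcatechin-8-carbaldehyde, via 8-lithio-penta-O-benzylcatechin 16 (not isolated)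
Conditions: n-BuLi, THF, −78 °C; DMF, −78 to 0 °C; H2O
Reagents that add atoms: N,N-dimethylformamide, CN(C)C=O
Why: Bromine–lithium exchange and formylation of the aryllithium with DMF (Bouveault type) place the aldehyde carbon, the future C4 of unit M, on C8 of unit L without touching the benzyl ethers at −78 °C.

Step 11
Reactants: 18 3′,4′-dihydroxyacetophenone
Product: 19 3′,4′-bis(benzyloxy)acetophenone
Conditions: BnBr, K2CO3, DMF, 60 °C
Reagents that add atoms: benzyl bromide, BrCc1ccccc1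
Why: Williamson etherification of both phenols of the catechol ketone.

Step 12
Reactants: 17 penta-O-benzylcatechin-8-carbaldehyde; 19 3′,4′-bis(benzyloxy)acetophenone
Product: 20 (E)-1-[3,4-bis(benzyloxy)phenyl]-3-(penta-O-benzylcatechin-8-yl)prop-2-en-1-one
Conditions: KOH, EtOH–THF, rt
Reagents that add atoms: none
Why: Claisen–Schmidt crossed aldol condensation between a non-enolisable aldehyde and a methyl ketone; E1cB dehydration gives the conjugated E-enone, which carries C2, C3 and C4 of unit M.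

Step 13
Reactants: 20 (E)-1-[3,4-bis(benzyloxy)phenyl]-3-(penta-O-benzylcatechin-8-yl)prop-2-en-1-one
Product: 21 [3,4-bis(benzyloxy)phenyl][(2R,3S)-3-(penta-O-benzylcatechin-8-yl)oxiran-2-yl]methanone
Conditions: poly-L-leucine, urea–H2O2, DBU, THF, rt
Reagents that add atoms: hydrogen peroxide (as its urea adduct), OO
Why: Juliá–Colonna epoxidation (Weitz–Scheffer conjugate addition of hydroperoxide and ring closure): the E-enone gives the trans-epoxide, the helical poly-L-leucine should select the face that sets the epoxide carbons as 2R,3S, and the basic medium together with the adjacent carbonyl spares the acid-labile trioxygenated benzylic epoxide.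

Step 14
Reactants: 21 [3,4-bis(benzyloxy)phenyl][(2R,3S)-3-(penta-O-benzylcatechin-8-yl)oxiran-2-yl]methanone
Product: 22 (S)-[3,4-bis(benzyloxy)phenyl][(2S,3S)-3-(penta-O-benzylcatechin-8-yl)oxiran-2-yl]methanol (erythro)
Conditions: Zn(BH4)2, Et2O–THF, −40 °C; aq. NaHCO3
Reagents that add atoms: none
Why: Chelation-controlled reduction of an α,β-epoxy ketone: zinc bridges the carbonyl and epoxide oxygens and hydride adds to the exposed carbonyl face, which should give the erythro (anti) alcohol with the S carbinol centre.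

Step 15
Reactants: 11 3-(benzyloxy)-2-(penta-O-benzylepicatechin-4β-yl)phenol; 22 erythro epoxy alcohol
Product: 23 threo aryl glycidyl ether: 1-{(R)-[3,4-bis(benzyloxy)phenyl][(2R,3S)-3-(penta-O-benzylcatechin-8-yl)oxiran-2-yl]methoxy}-3-(benzyloxy)-2-(penta-O-benzylepicatechin-4β-yl)benzene
Conditions: PPh3, DIAD, THF, 0 °C to rt
Reagents that add atoms: none
Why: Mitsunobu etherification: the phenol displaces the oxyphosphonium group by SN2 with inversion, turning the S carbinol into the R centre that becomes C2 of unit M (erythro alcohol to threo ether), while the adjacent epoxide oxygen inductively disfavours ionisation of the benzylic centre.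

Step 16
Reactants: 23 threo aryl glycidyl ether
Product: 24 tridecabenzyl ether of the target with the 3-OH of unit M free: penta-O-benzylepicatechin-(4β→8)-[(2R,3R,4R)-7,3′,4′-tris(benzyloxy)flavan-3-ol]-(4β→8)-penta-O-benzylcatechin
Conditions: BF3·OEt2 (0.3 equiv), CH2Cl2 (0.005 M), −78 °C; Et3N quench
Reagents that add atoms: none
Why: BF3 binds the epoxide oxygen and lengthens the benzylic C4–O bond, which the 2,4,6-trioxygenated ring A of unit L polarises strongly; C4a of the aryl ether ring (para to the 7-benzyloxy group, ortho to the ether oxygen, and the only free ortho carbon because C8 carries unit U) attacks C4 from the face opposite the departing oxygen and rearomatises, an intramolecular Friedel–Crafts epoxy–arene cyclisation of an aryl glycidyl ether as used for trans-4-arylchroman-3-ols. Ring C of unit M closes in the 6-endo-tet mode; the 5-exo alternative at C3 is not benzylic, and attack by the catechol ring on C2 would need a five-membered indane transition state without backside alignment. The new stereocentre C4 arises by inversion of the S epoxide carbon, so the trans-epoxide becomes the 3,4-trans (4R) relation, C3 keeps its oxygen, and C2, set in step 15, is not touched, which gives the 2,3-cis-3,4-trans unit. Two selectivities are needed: C4a over every other nucleophilic carbon, secured by the six-membered tether and the blocked C8, and SN2-like opening over free-cation chemistry (C4 epimer, hydride shift to a C3 ketone, intermolecular capture), secured by −78 °C, substoichiometric Lewis acid and high dilution so that ring closure should outrun full ionisation. The benzyl ethers and the benzyl-protected interflavan bond of unit U should tolerate BF3·OEt2 at this temperature.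

Step 17
Reactants: 24 tridecabenzyl ether
Product: 25 target (CNP0270097.1), epicatechin-(4β→8)-[(2R,3R,4R)-3,7,3′,4′-tetrahydroxyflavan]-(4β→8)-catechin
Conditions: H2 (1 atm), Pd(OH)2/C, THF–MeOH–H2O, rt
Reagents that add atoms: none
Why: Heterogeneous hydrogenolysis cleaves the thirteen O-benzyl groups as toluene, while the interflavan C4–C8 bonds, the pyran C2–O1 bonds and all eight stereocentres should be unaffected under neutral conditions at room temperature.

**Compound list**

1 | (−)-epicatechin | Oc1cc(O)c2c(c1)O[C@H](c1ccc(O)c(O)c1)[C@H](O)C2 | starting material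
2 | 5,7,3′,4′-tetra-O-benzyl-(−)-epicatechin | O(Cc9ccccc9)c1cc(OCc9ccccc9)c2c(c1)O[C@H](c7ccc(OCc9ccccc9)c(OCc9ccccc9)c7)[C@H](O)C2 | intermediate
3 | 3,5,7,3′,4′-penta-O-benzyl-(−)-epicatechin | O(Cc9ccccc9)c1cc(OCc9ccccc9)c2c(c1)O[C@H](c7ccc(OCc9ccccc9)c(OCc9ccccc9)c7)[C@H](OCc9ccccc9)C2 | intermediate
4 | 4β-(2-ethoxyethoxy)-penta-O-benzylepicatechin (2,3-cis-3,4-trans) | O(Cc9ccccc9)c1cc(OCc9ccccc9)c2c(c1)O[C@H](c7ccc(OCc9ccccc9)c(OCc9ccccc9)c7)[C@H](OCc9ccccc9)[C@H]2OCCOCC | intermediate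
5 | cyclohexane-1,3-dione | O=C1CCCC(=O)C1 | starting material
6 | 2-(penta-O-benzylepicatechin-4β-yl)cyclohexane-1,3-dione, drawn as the enol 3-hydroxy-2-substituted cyclohex-2-en-1-one | O(Cc9ccccc9)c1cc(OCc9ccccc9)c2c(c1)O[C@H](c7ccc(OCc9ccccc9)c(OCc9ccccc9)c7)[C@H](OCc9ccccc9)[C@H]2C1=C(O)CCCC1=O | intermediate
7 | 3-(benzyloxy)-2-(penta-O-benzylepicatechin-4β-yl)cyclohex-2-en-1-one | O(Cc9ccccc9)c1cc(OCc9ccccc9)c2c(c1)O[C@H](c7ccc(OCc9ccccc9)c(OCc9ccccc9)c7)[C@H](OCc9ccccc9)[C@H]2C1=C(OCc9ccccc9)CCCC1=O | intermediate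
8 | 6-(phenylselanyl) derivative of 7, both epimers at C6 of the cyclohexenone (not isolated) | O(Cc9ccccc9)c1cc(OCc9ccccc9)c2c(c1)O[C@H](c7ccc(OCc9ccccc9)c(OCc9ccccc9)c7)[C@H](OCc9ccccc9)[C@H]2C1=C(OCc9ccccc9)CCC([Se]c9ccccc9)C1=O | intermediate
9 | selenoxide of 8 (not isolated) | O(Cc9ccccc9)c1cc(OCc9ccccc9)c2c(c1)O[C@H](c7ccc(OCc9ccccc9)c(OCc9ccccc9)c7)[C@H](OCc9ccccc9)[C@H]2C1=C(OCc9ccccc9)CCC([Se](=O)c9ccccc9)C1=O | intermediate
10 | 3-(benzyloxy)-2-(penta-O-benzylepicatechin-4β-yl)cyclohexa-2,5-dien-1-one (not isolated) | O(Cc9ccccc9)c1cc(OCc9ccccc9)c2c(c1)O[C@H](c7ccc(OCc9ccccc9)c(OCc9ccccc9)c7)[C@H](OCc9ccccc9)[C@H]2C1=C(OCc9ccccc9)CC=CC1=O | intermediate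
11 | 3-(benzyloxy)-2-(penta-O-benzylepicatechin-4β-yl)phenol | O(Cc9ccccc9)c1cc(OCc9ccccc9)c2c(c1)O[C@H](c7ccc(OCc9ccccc9)c(OCc9ccccc9)c7)[C@H](OCc9ccccc9)[C@H]2c1c(OCc9ccccc9)cccc1O | intermediate
12 | (+)-catechin | Oc1cc(O)c2c(c1)O[C@H](c1ccc(O)c(O)c1)[C@@H](O)C2 | starting material
13 | 5,7,3′,4′-tetra-O-benzyl-(+)-catechin | O(Cc9ccccc9)c1cc(OCc9ccccc9)c2c(c1)O[C@H](c7ccc(OCc9ccccc9)c(OCc9ccccc9)c7)[C@@H](O)C2 | intermediate
14 | 3,5,7,3′,4′-penta-O-benzyl-(+)-catechin | O(Cc9ccccc9)c1cc(OCc9ccccc9)c2c(c1)O[C@H](c7ccc(OCc9ccccc9)c(OCc9ccccc9)c7)[C@@H](OCc9ccccc9)C2 | intermediate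
15 | 8-bromo-penta-O-benzylcatechin | Brc1c(OCc9ccccc9)cc(OCc9ccccc9)c2c1O[C@H](c7ccc(OCc9ccccc9)c(OCc9ccccc9)c7)[C@@H](OCc9ccccc9)C2 | intermediate
16 | 8-lithio-penta-O-benzylcatechin (not isolated) | [Li]c1c(OCc9ccccc9)cc(OCc9ccccc9)c2c1O[C@H](c7ccc(OCc9ccccc9)c(OCc9ccccc9)c7)[C@@H](OCc9ccccc9)C2 | intermediate
17 | penta-O-benzylcatechin-8-carbaldehyde | O=Cc1c(OCc9ccccc9)cc(OCc9ccccc9)c2c1O[C@H](c7ccc(OCc9ccccc9)c(OCc9ccccc9)c7)[C@@H](OCc9ccccc9)C2 | intermediate
18 | 3′,4′-dihydroxyacetophenone | CC(=O)c1ccc(O)c(O)c1 | starting material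
19 | 3′,4′-bis(benzyloxy)acetophenone | CC(=O)c7ccc(OCc9ccccc9)c(OCc9ccccc9)c7 | intermediate
20 | (E)-1-[3,4-bis(benzyloxy)phenyl]-3-(penta-O-benzylcatechin-8-yl)prop-2-en-1-one | O=C(c7ccc(OCc9ccccc9)c(OCc9ccccc9)c7)/C=C/c1c(OCc9ccccc9)cc(OCc9ccccc9)c2c1O[C@H](c7ccc(OCc9ccccc9)c(OCc9ccccc9)c7)[C@@H](OCc9ccccc9)C2 | intermediate
21 | [3,4-bis(benzyloxy)phenyl][(2R,3S)-3-(penta-O-benzylcatechin-8-yl)oxiran-2-yl]methanone (trans-epoxy ketone) | O=C(c7ccc(OCc9ccccc9)c(OCc9ccccc9)c7)[C@@H]4O[C@H]4c1c(OCc9ccccc9)cc(OCc9ccccc9)c2c1O[C@H](c7ccc(OCc9ccccc9)c(OCc9ccccc9)c7)[C@@H](OCc9ccccc9)C2 | intermediate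
22 | (S)-[3,4-bis(benzyloxy)phenyl][(2S,3S)-3-(penta-O-benzylcatechin-8-yl)oxiran-2-yl]methanol (erythro, trans-epoxide) | O[C@@H](c7ccc(OCc9ccccc9)c(OCc9ccccc9)c7)[C@@H]4O[C@H]4c1c(OCc9ccccc9)cc(OCc9ccccc9)c2c1O[C@H](c7ccc(OCc9ccccc9)c(OCc9ccccc9)c7)[C@@H](OCc9ccccc9)C2 | intermediate
23 | threo aryl glycidyl ether, key-step precursor (future C2 R, C3 R, C4 S of unit M; unit U on the aryl ether ring, unit L on the trans-epoxide) | O(Cc9ccccc9)c1cc(OCc9ccccc9)c2c(c1)O[C@H](c7ccc(OCc9ccccc9)c(OCc9ccccc9)c7)[C@H](OCc9ccccc9)[C@H]2c1c(OCc9ccccc9)cccc1O[C@H](c7ccc(OCc9ccccc9)c(OCc9ccccc9)c7)[C@@H]4O[C@H]4c1c(OCc9ccccc9)cc(OCc9ccccc9)c2c1O[C@H](c7ccc(OCc9ccccc9)c(OCc9ccccc9)c7)[C@@H](OCc9ccccc9)C2 | intermediate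
24 | tridecabenzyl ether of the target, 3-OH of unit M free (unit M 2R,3R,4R) | O(Cc9ccccc9)c1cc(OCc9ccccc9)c2c(c1)O[C@H](c7ccc(OCc9ccccc9)c(OCc9ccccc9)c7)[C@H](OCc9ccccc9)[C@H]2c1c(OCc9ccccc9)ccc2c1O[C@H](c7ccc(OCc9ccccc9)c(OCc9ccccc9)c7)[C@H](O)[C@H]2c1c(OCc9ccccc9)cc(OCc9ccccc9)c2c1O[C@H](c7ccc(OCc9ccccc9)c(OCc9ccccc9)c7)[C@@H](OCc9ccccc9)C2 | intermediate
25 | CNP0270097.1, epicatechin-(4β→8)-[(2R,3R,4R)-3,7,3′,4′-tetrahydroxyflavan]-(4β→8)-catechin | Oc1cc(O)c2c(c1)O[C@H](c1ccc(O)c(O)c1)[C@H](O)[C@H]2c1c(O)ccc2c1O[C@H](c1ccc(O)c(O)c1)[C@H](O)[C@H]2c1c(O)cc(O)c2c1O[C@H](c1ccc(O)c(O)c1)[C@@H](O)C2 | target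

**Step count and risks**

Total: 17 steps. Longest linear sequence: 10 steps (12 → 13 → 14 → 15 → 17 → 20 → 21 → 22 → 23 → 24 → 25).

Steps most likely to fail:

1. Step 16 (epoxide–arene closure). The C4–O bond, flanked by the trioxygenated ring, may ionise fully before C4a bonds. Inversion would then be lost (C4 epimer), hydride could shift to give a C3 ketone, or the cation could be captured by another molecule. The fallback sets out from phenol 11 and returns at 24: ring C of unit M is closed before unit L is attached, and L is introduced by Lewis-acid coupling of a cyclic flavan-4-yl cation, whose 3,4-trans selectivity does not depend on an SN2 course. Commercial 3,4-bis(benzyloxy)benzaldehyde and CH2=CHMgBr (THF, 0 °C) would give racemic 1-[3,4-bis(benzyloxy)phenyl]prop-2-en-1-ol F1. Sharpless kinetic resolution (Ti(OiPr)4, L-(+)-diisopropyl tartrate, t-BuOOH, 4 Å molecular sieves, CH2Cl2, −20 °C) would convert its R enantiomer into the erythro epoxy alcohol (S)-[3,4-bis(benzyloxy)phenyl][(R)-oxiran-2-yl]methanol F2. Mitsunobu coupling of F2 with 11 (PPh3, DIAD, THF) would give the threo glycidyl ether F3. BF3·OEt2 in CH2Cl2 (−78 to −20 °C) would close ring C by 6-endo attack of C4a on the terminal epoxide carbon, which cannot form a stabilised cation, giving the 2,3-cis flavan-3-ol F4 (unit U at C8, C4 unsubstituted). DDQ and 2-ethoxyethanol in CH2Cl2 would oxidise the only unsubstituted activated benzylic methylene, C4 of unit M, to the 4β-(2-ethoxyethoxy) derivative F5. TMSOTf-catalysed coupling of F5 with an excess of penta-O-benzylcatechin 14 (CH2Cl2, −78 °C), which reacts at C8 and anti to the 3-hydroxyl group, would give 24.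

2. Step 13 (asymmetric epoxidation). Hydroperoxide addition to the hindered, donor-substituted enone may be slow, and the polymer catalyst may control the face poorly for so large a substrate. The fallback sets out from enone 20 and returns at 22, so step 14 is skipped. 1,2-Reduction with iBu2AlH (CH2Cl2, −78 °C, basic work-up) would give the allylic alcohol (E)-1-[3,4-bis(benzyloxy)phenyl]-3-(penta-O-benzylcatechin-8-yl)prop-2-en-1-ol F6 as both carbinol epimers. A Sharpless kinetic resolution (Ti(OtBu)4, L-(+)-diisopropyl tartrate, t-BuOOH, 4 Å molecular sieves, CH2Cl2, −25 °C, basic work-up) would epoxidise only the 1R epimer, on the alkene face that gives the erythro epoxy alcohol 22. The unreacted 1S epimer can be re-oxidised to 20 with MnO2. This path exposes the labile epoxide to a titanium alkoxide, which is why it is the reserve and not the main route.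

3. Step 15 (Mitsunobu etherification). Capture of the activated benzylic carbinol by the hindered, weakly acidic phenol may be slow, so the oxyphosphonium intermediate could ionise, with loss of inversion, epoxide migration or elimination. The fallback sets out from dione adduct 6 (with epoxy alcohol 22) and returns at 23; it uses the far more acidic vinylogous acid as the Mitsunobu partner and builds the arene afterwards. Mitsunobu O-alkylation of 6 with 22 (PPh3, DIAD, THF, 0 °C) would give, with the same inversion, the 3-alkoxycyclohex-2-en-1-one F7. Kinetic α′-deprotonation (LiN(iPr)2, THF, −78 °C) and dehydrogenation with N-tert-butylbenzenesulfinimidoyl chloride would give the cyclohexa-2,5-dienone F8, which tautomerises to the phenol F9. Benzylation (BnBr, K2CO3, DMF) would give 23.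

**Further compounds**

F1 | step 16 | rac-1-[3,4-bis(benzyloxy)phenyl]prop-2-en-1-ol | OC(C=C)c7ccc(OCc9ccccc9)c(OCc9ccccc9)c7
F2 | step 16 | (S)-[3,4-bis(benzyloxy)phenyl][(R)-oxiran-2-yl]methanol (erythro) | O[C@@H](c7ccc(OCc9ccccc9)c(OCc9ccccc9)c7)[C@@H]4OC4
F3 | step 16 | threo glycidyl ether of 11 with a terminal epoxide: 1-{(R)-[3,4-bis(benzyloxy)phenyl][(R)-oxiran-2-yl]methoxy}-3-(benzyloxy)-2-(penta-O-benzylepicatechin-4β-yl)benzene | O(Cc9ccccc9)c1cc(OCc9ccccc9)c2c(c1)O[C@H](c7ccc(OCc9ccccc9)c(OCc9ccccc9)c7)[C@H](OCc9ccccc9)[C@H]2c1c(OCc9ccccc9)cccc1O[C@H](c7ccc(OCc9ccccc9)c(OCc9ccccc9)c7)[C@@H]4OC4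
F4 | step 16 | penta-O-benzylepicatechin-(4β→8)-[(2R,3R)-7,3′,4′-tris(benzyloxy)flavan-3-ol] (2,3-cis, C4 unsubstituted) | O(Cc9ccccc9)c1cc(OCc9ccccc9)c2c(c1)O[C@H](c7ccc(OCc9ccccc9)c(OCc9ccccc9)c7)[C@H](OCc9ccccc9)[C@H]2c1c(OCc9ccccc9)ccc2c1O[C@H](c7ccc(OCc9ccccc9)c(OCc9ccccc9)c7)[C@H](O)C2
F5 | step 16 | 4β-(2-ethoxyethoxy) derivative of F4 (2,3-cis-3,4-trans in unit M) | O(Cc9ccccc9)c1cc(OCc9ccccc9)c2c(c1)O[C@H](c7ccc(OCc9ccccc9)c(OCc9ccccc9)c7)[C@H](OCc9ccccc9)[C@H]2c1c(OCc9ccccc9)ccc2c1O[C@H](c7ccc(OCc9ccccc9)c(OCc9ccccc9)c7)[C@H](O)[C@H]2OCCOCC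
F6 | step 13 | (E)-1-[3,4-bis(benzyloxy)phenyl]-3-(penta-O-benzylcatechin-8-yl)prop-2-en-1-ol, both epimers at the carbinol carbon | OC(c7ccc(OCc9ccccc9)c(OCc9ccccc9)c7)/C=C/c1c(OCc9ccccc9)cc(OCc9ccccc9)c2c1O[C@H](c7ccc(OCc9ccccc9)c(OCc9ccccc9)c7)[C@@H](OCc9ccccc9)C2
F7 | step 15 | 3-{(R)-[3,4-bis(benzyloxy)phenyl][(2R,3S)-3-(penta-O-benzylcatechin-8-yl)oxiran-2-yl]methoxy}-2-(penta-O-benzylepicatechin-4β-yl)cyclohex-2-en-1-one | O(Cc9ccccc9)c1cc(OCc9ccccc9)c2c(c1)O[C@H](c7ccc(OCc9ccccc9)c(OCc9ccccc9)c7)[C@H](OCc9ccccc9)[C@H]2C1=C(CCCC1=O)O[C@H](c7ccc(OCc9ccccc9)c(OCc9ccccc9)c7)[C@@H]4O[C@H]4c1c(OCc9ccccc9)cc(OCc9ccccc9)c2c1O[C@H](c7ccc(OCc9ccccc9)c(OCc9ccccc9)c7)[C@@H](OCc9ccccc9)C2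
F8 | step 15 | cyclohexa-2,5-dien-1-one obtained from F7 by α′,β′-dehydrogenation (not isolated) | O(Cc9ccccc9)c1cc(OCc9ccccc9)c2c(c1)O[C@H](c7ccc(OCc9ccccc9)c(OCc9ccccc9)c7)[C@H](OCc9ccccc9)[C@H]2C1=C(CC=CC1=O)O[C@H](c7ccc(OCc9ccccc9)c(OCc9ccccc9)c7)[C@@H]4O[C@H]4c1c(OCc9ccccc9)cc(OCc9ccccc9)c2c1O[C@H](c7ccc(OCc9ccccc9)c(OCc9ccccc9)c7)[C@@H](OCc9ccccc9)C2
F9 | step 15 | phenol corresponding to 23 without the 7-O-benzyl group of unit M | O(Cc9ccccc9)c1cc(OCc9ccccc9)c2c(c1)O[C@H](c7ccc(OCc9ccccc9)c(OCc9ccccc9)c7)[C@H](OCc9ccccc9)[C@H]2c1c(O)cccc1O[C@H](c7ccc(OCc9ccccc9)c(OCc9ccccc9)c7)[C@@H]4O[C@H]4c1c(OCc9ccccc9)cc(OCc9ccccc9)c2c1O[C@H](c7ccc(OCc9ccccc9)c(OCc9ccccc9)c7)[C@@H](OCc9ccccc9)C2
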